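**Plan**
- Cuts: the p-coumaroyl arm on O4 is severed twice, at the O4–C(acyl) bond and at its Cα=Cβ double bond, leaving a two-carbon ketenylidene phosphorane and 4-acetoxybenzaldehyde; the caffeoyl arm is severed once, at O3–C(acyl).
- Enabling feature: with C1–CO2H and O5 tied into the 1,5-lactone, the cyclohexane ring is locked so that O3 is equatorial and O4 is axial, pinched between the C3 ester and C5. O3 accepts a whole acyl chloride; O4 is better reached by a small linear cumulene from which the arm is then grown.
- Forward order: quinic acid → 3,4-acetonide 1,5-lactone → O1 Troc carbonate → 3,4-diol → O3 caffeate → O4 ester ylide and Wittig with the aldehyde → Troc removal → acid hydrolysis of the aryl acetates and the lactone.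
- O1 is capped because a free α-hydroxy lactone would itself add to the cumulene and could then olefinate its own lactone carbonyl (tetronate formation).
- Stereochemistry: C1, C3, C4 and C5 come unchanged from (−)-quinic acid, since no C–O bond at a stereocentre is ever broken; the caffeoyl E-alkene comes from caffeic acid and the coumaroyl E-alkene from the stabilised ylide.

Key step: step 7

Assumption: quinic acid numbering is used throughout (C1 bears CO2H; O1, O3 and O4 lie on one face of the ring, O5 and CO2H on the other), so the target is 3-O-caffeoyl-4-O-p-coumaroylquinic acid. Troc = 2,2,2-trichloroethoxycarbonyl; "quinide" = quinic acid 1,5-lactone.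

**Route**

Step 1
Reactants: 1 (−)-quinic acid
Product: 2 3,4-O-isopropylidene-1,5-quinide (1,5-lactone with O3 and O4 bridged by CMe2; 1-OH free)
Conditions: Me2C(OMe)2, TsOH·H2O (cat.), acetone, reflux; NaHCO3 quench
Reagents that add atoms: 2,2-dimethoxypropane, COC(C)(C)OC
Why: Acid-catalysed transacetalisation should place the isopropylidene on the cis-3,4-diol while the syn-disposed C1 carboxyl and 5-OH close the γ-lactone (Fischer-type lactonisation, water scavenged by the excess acetal), with no stereocentre touched.

Step 2
Reactants: 2 3,4-O-isopropylidene-1,5-quinide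
Product: 3 1-O-Troc-3,4-O-isopropylidene-1,5-quinide
Conditions: TrocCl, pyridine, DMAP (cat.), CH2Cl2, 0 °C → rt
Reagents that add atoms: 2,2,2-trichloroethyl chloroformate, O=C(Cl)OCC(Cl)(Cl)Cl
Why: DMAP-catalysed chloroformate acylation (carbonate formation) of the only free hydroxyl, the equatorial tertiary 1-OH, should proceed cleanly since O3, O4 and O5 are all blocked.

Step 3
Reactants: 3 1-O-Troc-3,4-O-isopropylidene-1,5-quinide
Product: 4 1-O-Troc-1,5-quinide (free cis-3,4-diol; O3–H equatorial, O4–H axial)
Conditions: TFA/H2O (9:1), 0 °C → rt, short contact; co-evaporation with toluene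
Reagents that add atoms: none
Why: Acid-catalysed acetal hydrolysis should release the 3,4-diol, the Troc carbonate and the bridged lactone both tolerating brief exposure to aqueous TFA.

Step 4
Reactants: 5 caffeic acid
Product: 6 (E)-3,4-diacetoxycinnamic acid (di-O-acetylcaffeic acid)
Conditions: Ac2O, aq. NaOH, 0 °C, Ar; then aq. HCl to pH 2
Reagents that add atoms: acetic anhydride, CC(=O)OC(C)=O
Why: Schotten–Baumann O-acetylation of the two phenoxides is fast in cold aqueous base, the carboxylate keeps no acyl group in water, and acidification should precipitate the free acid with the E-alkene intact.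

Step 5
Reactants: 6 (E)-3,4-diacetoxycinnamic acid
Product: 7 (E)-3,4-diacetoxycinnamoyl chloride
Conditions: (COCl)2, DMF (cat.), CH2Cl2, 0 °C → rt; volatiles removed, used crude
Reagents that add atoms: oxalyl chloride, O=C(Cl)C(=O)Cl
Why: Vilsmeier-type activation with oxalyl chloride and catalytic DMF converts the acid into its chloride under conditions that leave aryl acetates and the alkene geometry alone.

Step 6
Reactants: 4 1-O-Troc-1,5-quinide; 7 (E)-3,4-diacetoxycinnamoyl chloride
Product: 8 1-O-Troc-3-O-(3,4-di-O-acetylcaffeoyl)-1,5-quinide (4-OH free)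
Conditions: 7 (1.05 equiv, slow addition), pyridine, DMAP (cat.), CH2Cl2, −20 → 0 °C
Reagents that add atoms: none
Why: Regioselective nucleophilic-catalysis acylation of a cis-diol: in the lactone-locked chair O3–H is equatorial and open while O4–H is axial and shielded, so one equivalent of acid chloride at low temperature should acylate O3.

Step 7
Reactants: 8 1-O-Troc-3-O-(3,4-di-O-acetylcaffeoyl)-1,5-quinide; 9 (triphenylphosphoranylidene)ketene; 10 4-acetoxybenzaldehyde
Product: 12 1-O-Troc-3-O-(3,4-di-O-acetylcaffeoyl)-4-O-(4-O-acetyl-p-coumaroyl)-1,5-quinide, via ester ylide 11 (not isolated)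
Conditions: 9 (1.3 equiv), toluene, 80 °C, Ar; then 10 (2 equiv), 100 °C, one pot
Reagents that add atoms: none
Why: The O4–H adds across the C=C of the cumulated ylide (proton transfer to the ylidic carbon, then capture of the ketenyl phosphonium by the alkoxide) to give the carbonyl-stabilised ester ylide 11, which olefinates 4-acetoxybenzaldehyde through an oxaphosphetane that collapses to the enoate and Ph3P=O. This is the known three-component alcohol/ketenylidenetriphenylphosphorane/aldehyde enoate synthesis (addition–Wittig cascade). No ring is closed and no stereocentre is created; the only new stereo-element is the alkene, whose E geometry follows from the reversible oxaphosphetane formation typical of a stabilised ylide. Site selectivity is secured by the substrate: O4–H is the only hydroxyl left, because O1 is a carbonate, so neither addition at O1 nor olefination of the lactone carbonyl can compete. The linear two-carbon cumulene should reach the axial O4 between the C3 ester and C5 more easily than a bulky activated cinnamate, and the neutral, base-free medium should leave the C3 caffeate, the aryl acetates and the carbonate in place.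

Step 8
Reactants: 12 1-O-Troc-3-O-(3,4-di-O-acetylcaffeoyl)-4-O-(4-O-acetyl-p-coumaroyl)-1,5-quinide
Product: 13 3-O-(3,4-di-O-acetylcaffeoyl)-4-O-(4-O-acetyl-p-coumaroyl)-1,5-quinide (1-OH free)
Conditions: Zn dust, AcOH/THF, rt
Reagents that add atoms: none
Why: Reductive β-elimination of the trichloroethyl carbonate by zinc (Troc cleavage) should free O1 with loss of dichloroethene and CO2, while cinnamate esters, aryl acetates and the lactone are inert to Zn/AcOH.

Step 9
Reactants: 13 3-O-(3,4-di-O-acetylcaffeoyl)-4-O-(4-O-acetyl-p-coumaroyl)-1,5-quinide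
Product: 14 3-O-caffeoyl-4-O-p-coumaroylquinic acid (target)
Conditions: 1 M aq. HCl/THF, rt, Ar; reversed-phase purification
Reagents that add atoms: water, O
Why: Acid-catalysed ester hydrolysis should remove the three activated aryl acetates and open the strained bicyclic lactone by acyl–oxygen cleavage (C5 configuration retained) faster than it attacks the conjugated cinnamate esters, and the acidic medium disfavours the base-promoted O4→O5 acyl shift.

**Compound list**
1 | (−)-quinic acid | O[C@H]1[C@H](O)C[C@](O)(C(=O)O)C[C@H]1O | starting material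
2 | 3,4-O-isopropylidene-1,5-quinide | CC1(C)O[C@H]2[C@H]3C[C@](O)(C(=O)O3)C[C@H]2O1 | intermediate
3 | 1-O-Troc-3,4-O-isopropylidene-1,5-quinide | CC1(C)O[C@H]2[C@H]3C[C@](OC(=O)OCC(Cl)(Cl)Cl)(C(=O)O3)C[C@H]2O1 | intermediate
4 | 1-O-Troc-1,5-quinide | O[C@H]1[C@H]2C[C@](OC(=O)OCC(Cl)(Cl)Cl)(C(=O)O2)C[C@H]1O | intermediate
5 | caffeic acid | O=C(O)/C=C/c1ccc(O)c(O)c1 | starting material
6 | (E)-3,4-diacetoxycinnamic acid | O=C(O)/C=C/c1ccc(OC(C)=O)c(OC(C)=O)c1 | intermediate
7 | (E)-3,4-diacetoxycinnamoyl chloride | O=C(Cl)/C=C/c1ccc(OC(C)=O)c(OC(C)=O)c1 | intermediate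
8 | 1-O-Troc-3-O-(3,4-di-O-acetylcaffeoyl)-1,5-quinide | O[C@H]1[C@H]2C[C@](OC(=O)OCC(Cl)(Cl)Cl)(C(=O)O2)C[C@H]1OC(=O)/C=C/c1ccc(OC(C)=O)c(OC(C)=O)c1 | intermediate
9 | (triphenylphosphoranylidene)ketene | O=C=C=P(c1ccccc1)(c1ccccc1)c1ccccc1 | starting material
10 | 4-acetoxybenzaldehyde | O=Cc1ccc(OC(C)=O)cc1 | starting material
11 | 4-O-[(triphenylphosphoranylidene)acetyl] ester ylide of 8 | O=C(C=P(c1ccccc1)(c1ccccc1)c1ccccc1)O[C@H]1[C@H]2C[C@](OC(=O)OCC(Cl)(Cl)Cl)(C(=O)O2)C[C@H]1OC(=O)/C=C/c1ccc(OC(C)=O)c(OC(C)=O)c1 | intermediate
12 | 1-O-Troc-3-O-(3,4-di-O-acetylcaffeoyl)-4-O-(4-O-acetyl-p-coumaroyl)-1,5-quinide | O=C(/C=C/c1ccc(OC(C)=O)cc1)O[C@H]1[C@H]2C[C@](OC(=O)OCC(Cl)(Cl)Cl)(C(=O)O2)C[C@H]1OC(=O)/C=C/c1ccc(OC(C)=O)c(OC(C)=O)c1 | intermediate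
13 | 3-O-(3,4-di-O-acetylcaffeoyl)-4-O-(4-O-acetyl-p-coumaroyl)-1,5-quinide | O=C(/C=C/c1ccc(OC(C)=O)cc1)O[C@H]1[C@H]2C[C@](O)(C(=O)O2)C[C@H]1OC(=O)/C=C/c1ccc(OC(C)=O)c(OC(C)=O)c1 | intermediate
14 | 3-O-caffeoyl-4-O-p-coumaroylquinic acid | O=C(/C=C/c1ccc(O)cc1)O[C@H]1[C@H](O)C[C@](O)(C(=O)O)C[C@H]1OC(=O)/C=C/c1ccc(O)c(O)c1 | target

**Count**
Total steps: 9. Longest linear sequence: 7 steps (1, 2, 3, 6, 7, 8, 9 from quinic acid); the caffeic acid branch (4, 5) joins at step 6.

**Steps most likely to fail**

Step 7. The addition of the shielded axial hydroxyl to the cumulene may stall, or the nucleophilic ylide carbon may take an acetyl group from an aryl acetate or attack the trichloroethyl group before the aldehyde is consumed. The fallback sets out from 8 and comes back at 12, forming the same two bonds in two separate operations. Compound 8 is esterified at O4 with diethylphosphonoacetic acid (DCC, DMAP cat., CH2Cl2) to give the 4-O-(diethylphosphonoacetyl) ester F1. F1 is then condensed with 10 in a Horner–Wadsworth–Emmons reaction under Masamune–Roush conditions (LiCl, iPr2NEt, MeCN), which should give the E-enoate 12.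

Step 6. Discrimination between O3 and O4 may be poor, or acylation may run on to the 3,4-diester. The fallback sets out from 4 and comes back at 8, replacing kinetic acylation of the free diol by acylation of a preformed tin acetal. Compound 4 is heated with Bu2SnO in toluene with azeotropic removal of water to give the 3,4-O-dibutylstannylene acetal F2. F2 is treated with 7 in CH2Cl2 at low temperature; the stannylene should deliver the acyl group to the equatorial oxygen, and aqueous work-up then gives 8.

Step 9. The three aryl acetates may be lost slowly and unevenly in aqueous acid, so that during the long exposure the cinnamate esters begin to hydrolyse or the coumaroyl group drifts from O4 to the freed O5. The fallback sets out from 13 and comes back at 14, separating the two events. The aryl acetates are first removed by hydrazinolysis (hydrazine acetate, DMF, 0 °C → rt), which should spare the alkyl cinnamates and the lactone and give 3-O-caffeoyl-4-O-p-coumaroyl-1,5-quinide F3. The lactone of F3 alone is then opened in dilute aqueous HCl/THF, with a shorter acid exposure, to give 14.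

**Further compounds**
F1 | step 7 | 1-O-Troc-3-O-(3,4-di-O-acetylcaffeoyl)-4-O-(diethylphosphonoacetyl)-1,5-quinide | CCOP(=O)(CC(=O)O[C@H]1[C@H]2C[C@](OC(=O)OCC(Cl)(Cl)Cl)(C(=O)O2)C[C@H]1OC(=O)/C=C/c1ccc(OC(C)=O)c(OC(C)=O)c1)OCC
F2 | step 6 | 3,4-O-dibutylstannylene acetal of 1-O-Troc-1,5-quinide | CCCC[Sn]1(CCCC)O[C@H]2[C@H]3C[C@](OC(=O)OCC(Cl)(Cl)Cl)(C(=O)O3)C[C@H]2O1
F3 | step 9 | 3-O-caffeoyl-4-O-p-coumaroyl-1,5-quinide | O=C(/C=C/c1ccc(O)cc1)O[C@H]1[C@H]2C[C@](O)(C(=O)O2)C[C@H]1OC(=O)/C=C/c1ccc(O)c(O)c1
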